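**Assumption:** the target is taken exactly as drawn in the given SMILES, and both limonene enantiomers are bought in high enantiomeric purity.

## Retrosynthetic overview

1. The last stereocentre (secondary carbinol of ring A) comes from a hydroxyl-directed reduction of an α-hydroxy ketone, after global desilylation.
2. The central bond (ring A C3–CH2) comes from alkylation of the ring A ketone enolate with a ring B 2-(bromomethyl)allyl fragment; this also sets ring A C3.
3. The ring B fragment comes from (R)-limonene: C10 hydroxylation and bromination, then a new selenium-catalysed syn-bromohydroxylation of the ring alkene (sets C–OH and C–Br).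
4. The ring A fragment comes from (S)-limonene: epoxidation, trans-diaxial hydrolysis, oxidation to the α-ketol, silylation.
5. No ring is built: both cyclohexane rings are bought as the two limonene enantiomers; ring B is functionalised first, ring A second, then the two are joined.

## Route

Step 1
Reactants: 1 (R)-(+)-limonene
Product: 4 (R)-2-(4-methylcyclohex-3-en-1-yl)prop-2-en-1-ol, via allyllithium 2 (not isolated), via lithium allyltrimethoxyborate 3 (not isolated)
Conditions: n-BuLi, TMEDA, hexane, 23 °C, 24 h; B(OMe)3, THF, −78 °C; 30% aq. H2O2, 0 → 23 °C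
Reagents that add atoms: hydrogen peroxide, OO
Why: Kinetic allylic metalation by n-BuLi·TMEDA takes place at the isopropenyl methyl group (C10) and gives a 2-substituted allyllithium that does not include C4, so the stereocentre is kept, and borylation followed by borate oxidation (1,2-migration from boron to oxygen) gives the primary allylic alcohol; no new stereocentre.

Step 2
Reactants: 4 (R)-2-(4-methylcyclohex-3-en-1-yl)prop-2-en-1-ol
Product: 5 (R)-4-(3-bromoprop-1-en-2-yl)-1-methylcyclohex-1-ene
Conditions: CBr4, PPh3, CH2Cl2, 0 °C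
Reagents that add atoms: carbon tetrabromide, BrC(Br)(Br)Br
Why: Appel reaction of a primary allylic alcohol, in which SN2 and SN2′ displacement give the same bromide because the allyl unit is symmetrical; the trisubstituted alkene and the stereocentre are untouched.

Step 3
Reactants: 5 (R)-4-(3-bromoprop-1-en-2-yl)-1-methylcyclohex-1-ene
Product: 8 (1S,2R,4R)-2-bromo-4-(3-bromoprop-1-en-2-yl)-1-methylcyclohexan-1-ol, via hydroxy selenide 6 (not isolated), via bromoselenurane 7 (not isolated)
Conditions: (PhSe)2 (10 mol %), N-bromosuccinimide (1.1 equiv, added over 6 h), 4-MeC6H4SO3H·H2O (5 mol %), MeCN–H2O (20:1), −20 °C, dark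
Reagents that add atoms: N-bromosuccinimide, O=C1CCC(=O)N1Br; water, O
Why: Proposed new method: a selenium-redox-catalysed syn-bromohydroxylation in which the PhSe electrophile made from (PhSe)2 and N-bromosuccinimide adds reversibly to the electron-rich ring alkene only (the 2-(bromomethyl)allyl alkene is deactivated) and water opens the seleniranium ion in the Markovnikov, trans-diaxial (Fürst–Plattner) sense to give 6 with axial OH at C1 on the face of the C4 side chain and axial Se at C2, then N-bromosuccinimide, which oxidises divalent selenium far faster than it attacks a free alkene when kept at low concentration, gives the tetravalent selenium bromide 7, and finally bromide displaces the selenium nucleofuge at C2 by SN2 with inversion (approach syn to and hydrogen-bond-guided by the neutral axial OH, itself a poor three-ring neighbouring group in this weakly acidic medium) to return the PhSe–succinimide carrier and leave Br equatorial and cis to OH, so that net syn addition sets C1 (S) and C2 (R); the closest known reaction types are the selenium-redox-catalysed syn-dichlorination of alkenes and the stoichiometric bromodeselenenylation of alkyl phenyl selenides by Br2.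

Step 4
Reactants: 8 (1S,2R,4R)-2-bromo-4-(3-bromoprop-1-en-2-yl)-1-methylcyclohexan-1-ol
Product: 9 {[(1S,2R,4R)-2-bromo-4-(3-bromoprop-1-en-2-yl)-1-methylcyclohexyl]oxy}triethylsilane
Conditions: Et3SiOTf, 2,6-lutidine, CH2Cl2, −78 → 0 °C
Reagents that add atoms: triethylsilyl trifluoromethanesulfonate, CC[Si](CC)(CC)OS(=O)(=O)C(F)(F)F
Why: Silyl ether protection of the hindered tertiary hydroxyl with a silyl triflate and a non-nucleophilic base removes the acidic proton before the enolate step and prevents base-induced semipinacol ring contraction of the cis-bromohydrin; no stereocentre is touched.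

Step 5
Reactants: 10 (S)-(−)-limonene
Product: 13 (1R,2R,4S)-1-methyl-4-(prop-1-en-2-yl)cyclohexane-1,2-diol, via cis-epoxide 11 (not isolated), via trans-epoxide 12 (not isolated)
Conditions: mCPBA (1.0 equiv), CH2Cl2, 0 °C; then 1% aq. H2SO4, THF, 0 → 23 °C
Reagents that add atoms: 3-chloroperoxybenzoic acid, OOC(=O)c1cccc(Cl)c1; water, O
Why: Prilezhaev epoxidation of the more electron-rich ring alkene followed by acid-catalysed Fürst–Plattner opening, in which water attacks C1 of the cis-epoxide and C2 of the trans-epoxide, so both converge on the single trans-diaxial diol and the C1 carbinol of ring A is set (1R).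

Step 6
Reactants: 13 (1R,2R,4S)-1-methyl-4-(prop-1-en-2-yl)cyclohexane-1,2-diol
Product: 14 (2R,5S)-2-hydroxy-2-methyl-5-(prop-1-en-2-yl)cyclohexan-1-one
Conditions: 2-iodoxybenzoic acid (IBX), DMSO, 23 °C
Reagents that add atoms: none
Why: IBX oxidation (pentavalent iodine) converts the secondary hydroxyl of a 1,2-diol into the α-ketol without C–C cleavage, keeps the tertiary carbinol and deliberately erases C2, which is reset in step 10.

Step 7
Reactants: 14 (2R,5S)-2-hydroxy-2-methyl-5-(prop-1-en-2-yl)cyclohexan-1-one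
Product: 15 (2R,5S)-2-methyl-5-(prop-1-en-2-yl)-2-[(triethylsilyl)oxy]cyclohexan-1-one
Conditions: Et3SiOTf, 2,6-lutidine, CH2Cl2, −78 → 0 °C
Reagents that add atoms: triethylsilyl trifluoromethanesulfonate, CC[Si](CC)(CC)OS(=O)(=O)C(F)(F)F
Why: Silyl ether protection of the tertiary α-hydroxyl, which at −78 °C with a weak base is much faster than silyl enol ether formation, so the ketone can be enolised cleanly in the next step; no stereocentre is touched.

Step 8
Reactants: 15 (2R,5S)-2-methyl-5-(prop-1-en-2-yl)-2-[(triethylsilyl)oxy]cyclohexan-1-one; 9 {[(1S,2R,4R)-2-bromo-4-(3-bromoprop-1-en-2-yl)-1-methylcyclohexyl]oxy}triethylsilane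
Product: 17 (2R,5S,6R)-6-{2-[(1R,3R,4S)-3-bromo-4-methyl-4-[(triethylsilyl)oxy]cyclohexyl]prop-2-en-1-yl}-2-methyl-5-(prop-1-en-2-yl)-2-[(triethylsilyl)oxy]cyclohexan-1-one, via lithium enolate 16 (not isolated)
Conditions: 15 (1.3 equiv), LiN(iPr)2 (1.25 equiv), THF, −78 °C; then 9 (1.0 equiv), DMPU, −78 → −20 °C
Reagents that add atoms: none
Why: SN2 alkylation of a lithium enolate that can form on one side only by a primary allylic bromide, in which the electrophile approaches C6 anti to the neighbouring C5 isopropenyl group and to the C2 silyloxy group to give the 5,6-trans (6R) ketone, which is also the thermodynamic diequatorial and epimerisable isomer, while the equatorial secondary bromide of ring B has no antiperiplanar hydrogen and its tertiary oxygen is masked.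

Step 9
Reactants: 17 (2R,5S,6R)-6-{2-[(1R,3R,4S)-3-bromo-4-methyl-4-[(triethylsilyl)oxy]cyclohexyl]prop-2-en-1-yl}-2-methyl-5-(prop-1-en-2-yl)-2-[(triethylsilyl)oxy]cyclohexan-1-one
Product: 18 (2R,5S,6R)-6-{2-[(1R,3R,4S)-3-bromo-4-hydroxy-4-methylcyclohexyl]prop-2-en-1-yl}-2-hydroxy-2-methyl-5-(prop-1-en-2-yl)cyclohexan-1-one
Conditions: HF·pyridine, pyridine, THF, 0 → 23 °C
Reagents that add atoms: none
Why: Fluoride-driven cleavage of both tertiary triethylsilyl ethers (Si–F bond formation) under non-basic conditions, which avoids α-ketol rearrangement and semipinacol contraction of the cis-bromohydrin and leaves the alkenes and the alkyl bromide alone; no stereocentre is touched.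

Step 10
Reactants: 18 (2R,5S,6R)-6-{2-[(1R,3R,4S)-3-bromo-4-hydroxy-4-methylcyclohexyl]prop-2-en-1-yl}-2-hydroxy-2-methyl-5-(prop-1-en-2-yl)cyclohexan-1-one
Product: 19 (1R,2R,3R,4S)-3-{2-[(1R,3R,4S)-3-bromo-4-hydroxy-4-methylcyclohexyl]prop-2-en-1-yl}-1-methyl-4-(prop-1-en-2-yl)cyclohexane-1,2-diol
Conditions: Me4NBH(OAc)3 (5 equiv), MeCN–AcOH (1:1), −20 → 0 °C
Reagents that add atoms: none
Why: Hydroxyl-directed (Saksena–Evans) reduction, in which the axial tertiary hydroxyl next to the ketone exchanges onto boron and delivers hydride intramolecularly to the carbonyl face it sits on, overriding the normal axial attack and giving the secondary alcohol trans to the tertiary one (axial, 2R), while the reagent does not reduce unassisted ketones, alkenes or the bromide.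

## Compound list

1 | (R)-(+)-limonene, (4R)-1-methyl-4-(prop-1-en-2-yl)cyclohex-1-ene | CC(=C)[C@@H]1CCC(C)=CC1 | starting material
2 | (R)-[2-(4-methylcyclohex-3-en-1-yl)prop-2-en-1-yl]lithium (10-lithiolimonene, TMEDA-solvated) | [Li]CC(=C)[C@@H]1CCC(C)=CC1 | intermediate
3 | lithium (R)-trimethoxy[2-(4-methylcyclohex-3-en-1-yl)prop-2-en-1-yl]borate | [Li+].CO[B-](OC)(OC)CC(=C)[C@@H]1CCC(C)=CC1 | intermediate
4 | (R)-2-(4-methylcyclohex-3-en-1-yl)prop-2-en-1-ol | OCC(=C)[C@@H]1CCC(C)=CC1 | intermediate
5 | (R)-4-(3-bromoprop-1-en-2-yl)-1-methylcyclohex-1-ene | BrCC(=C)[C@@H]1CCC(C)=CC1 | intermediate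
6 | (1S,2S,4R)-4-(3-bromoprop-1-en-2-yl)-1-methyl-2-(phenylselanyl)cyclohexan-1-ol (OH and Se trans-diaxial, OH cis to the C4 side chain) | BrCC(=C)[C@@H]1CC[C@](C)(O)[C@@H]([Se]c2ccccc2)C1 | intermediate
7 | (1S,2S,4R)-2-[bromo(phenyl)(2,5-dioxopyrrolidin-1-yl)-λ4-selanyl]-4-(3-bromoprop-1-en-2-yl)-1-methylcyclohexan-1-ol | BrCC(=C)[C@@H]1CC[C@](C)(O)[C@@H]([Se](Br)(c2ccccc2)N2C(=O)CCC2=O)C1 | intermediate
8 | (1S,2R,4R)-2-bromo-4-(3-bromoprop-1-en-2-yl)-1-methylcyclohexan-1-ol (OH axial, Br equatorial, OH, Br and side chain all cis) | BrCC(=C)[C@@H]1CC[C@](C)(O)[C@H](Br)C1 | intermediate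
9 | {[(1S,2R,4R)-2-bromo-4-(3-bromoprop-1-en-2-yl)-1-methylcyclohexyl]oxy}triethylsilane | BrCC(=C)[C@@H]1CC[C@](C)(O[Si](CC)(CC)CC)[C@H](Br)C1 | intermediate
10 | (S)-(−)-limonene, (4S)-1-methyl-4-(prop-1-en-2-yl)cyclohex-1-ene | CC(=C)[C@H]1CCC(C)=CC1 | starting material
11 | cis-(S)-limonene 1,2-oxide, (1S,2R,4S), epoxide oxygen trans to the isopropenyl group | C1[C@@H](C(=C)C)CC[C@]2(C)O[C@H]12 | intermediate
12 | trans-(S)-limonene 1,2-oxide, (1R,2S,4S), epoxide oxygen cis to the isopropenyl group | C1[C@@H](C(=C)C)CC[C@@]2(C)O[C@@H]12 | intermediate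
13 | (1R,2R,4S)-1-methyl-4-(prop-1-en-2-yl)cyclohexane-1,2-diol (trans-diaxial diol) | C1[C@@H](C(=C)C)CC[C@@](C)(O)[C@@H]1O | intermediate
14 | (2R,5S)-2-hydroxy-2-methyl-5-(prop-1-en-2-yl)cyclohexan-1-one | C1[C@@H](C(=C)C)CC[C@@](C)(O)C1=O | intermediate
15 | (2R,5S)-2-methyl-5-(prop-1-en-2-yl)-2-[(triethylsilyl)oxy]cyclohexan-1-one | C1[C@@H](C(=C)C)CC[C@@](C)(O[Si](CC)(CC)CC)C1=O | intermediate
16 | lithium (3S,6R)-6-methyl-3-(prop-1-en-2-yl)-6-[(triethylsilyl)oxy]cyclohex-1-en-1-olate | [Li]OC1=C[C@@H](C(=C)C)CC[C@@]1(C)O[Si](CC)(CC)CC | intermediate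
17 | (2R,5S,6R)-6-{2-[(1R,3R,4S)-3-bromo-4-methyl-4-[(triethylsilyl)oxy]cyclohexyl]prop-2-en-1-yl}-2-methyl-5-(prop-1-en-2-yl)-2-[(triethylsilyl)oxy]cyclohexan-1-one | C=C(C[C@@H]1[C@@H](C(=C)C)CC[C@@](C)(O[Si](CC)(CC)CC)C1=O)[C@@H]1CC[C@](C)(O[Si](CC)(CC)CC)[C@H](Br)C1 | intermediate
18 | (2R,5S,6R)-6-{2-[(1R,3R,4S)-3-bromo-4-hydroxy-4-methylcyclohexyl]prop-2-en-1-yl}-2-hydroxy-2-methyl-5-(prop-1-en-2-yl)cyclohexan-1-one | C=C(C[C@@H]1[C@@H](C(=C)C)CC[C@@](C)(O)C1=O)[C@@H]1CC[C@](C)(O)[C@H](Br)C1 | intermediate
19 | (1R,2R,3R,4S)-3-{2-[(1R,3R,4S)-3-bromo-4-hydroxy-4-methylcyclohexyl]prop-2-en-1-yl}-1-methyl-4-(prop-1-en-2-yl)cyclohexane-1,2-diol | C=C(C[C@@H]1[C@@H](C(=C)C)CC[C@@](C)(O)[C@@H]1O)[C@@H]1CC[C@](C)(O)[C@H](Br)C1 | target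

## Step count and risks

Total steps: 10. Longest linear sequence: 7 (steps 1–4, then 8–10).

**Step 3 (the proposed new step).** It may fail through background anti-bromohydroxylation by N-bromosuccinimide, through epoxide formation by the neighbouring hydroxyl (which would lead to the trans-bromohydrin), or through elimination at the tetravalent selenium stage. The fallback uses known chemistry, sets out from 5 and comes back at 8; it replaces alkene difunctionalisation by C–O activation and SN2 inversion. Prilezhaev epoxidation of 5 (mCPBA, CH2Cl2, 0 °C, ring alkene only) gives the epoxide pair, the (1R,2S,4R)-epoxide F1 and the (1S,2R,4R)-epoxide F2. Cold 1% aq. HClO4 in THF opens both trans-diaxially to the single (1S,2S,4R)-diol F3. Tf2O with 2,6-di-tert-butyl-4-methylpyridine (CH2Cl2, −78 °C) sulfonylates only the secondary axial hydroxyl to the hydroxy triflate F4, which is not isolated; Bu4NBr added at −78 → 0 °C displaces it by SN2 with inversion to give 8. This fallback shares the hindered SN2 geometry at C2 with the main step, so it removes the catalysis risks but not the intrinsic displacement risk.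

**Step 8 (fragment union).** The enolate is hindered and the SN2 reaction may be slow or unselective. The fallback sets out from 15 and 9 and comes back at 17; it changes the C–C bond-forming event from SN2 displacement to a Tsuji–Trost allylation. Enolate 16 is generated as before and treated with 9 in the presence of Pd(PPh3)4 (5 mol %) and LiCl in THF at 0 °C. Oxidative addition of zerovalent palladium into the allylic C–Br bond gives a symmetrical 2-substituted π-allylpalladium species that the enolate attacks at either terminus, again anti to the isopropenyl group; the secondary alkyl bromide does not react with Pd(PPh3)4 at this temperature. No new compound is made (F0).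

**Step 10 (directed reduction).** Ligand exchange at the hindered tertiary hydroxyl may be slow, and undirected hydride attack gives the wrong epimer. The fallback sets out from 18 and comes back at 19; it accepts substrate control and then inverts. NaBH4 in MeOH at −20 °C attacks axially and gives the C2-epimeric cis-diol F5. Mitsunobu reaction (4-O2NC6H4CO2H, DIAD, PPh3, toluene, 0 → 23 °C) inverts the equatorial secondary carbinol, whose leaving group has no antiperiplanar hydrogen, to the axial 4-nitrobenzoate F6. K2CO3 in MeOH at 0 °C then gives 19.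

## Further compounds

F1 | step 3 | (1R,2S,4R)-4-(3-bromoprop-1-en-2-yl)-1,2-epoxy-1-methylcyclohexane (epoxide oxygen trans to the side chain) | BrCC(=C)[C@@H]1CC[C@@]2(C)O[C@H]2C1
F2 | step 3 | (1S,2R,4R)-4-(3-bromoprop-1-en-2-yl)-1,2-epoxy-1-methylcyclohexane (epoxide oxygen cis to the side chain) | BrCC(=C)[C@@H]1CC[C@]2(C)O[C@@H]2C1
F3 | step 3 | (1S,2S,4R)-4-(3-bromoprop-1-en-2-yl)-1-methylcyclohexane-1,2-diol (trans-diaxial) | BrCC(=C)[C@@H]1CC[C@](C)(O)[C@@H](O)C1
F4 | step 3 | (1S,2S,5R)-5-(3-bromoprop-1-en-2-yl)-2-hydroxy-2-methylcyclohexyl trifluoromethanesulfonate | BrCC(=C)[C@@H]1CC[C@](C)(O)[C@@H](OS(=O)(=O)C(F)(F)F)C1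
F0 | step 8 | none | none
F5 | step 10 | (1R,2S,3R,4S)-3-{2-[(1R,3R,4S)-3-bromo-4-hydroxy-4-methylcyclohexyl]prop-2-en-1-yl}-1-methyl-4-(prop-1-en-2-yl)cyclohexane-1,2-diol | C=C(C[C@@H]1[C@@H](C(=C)C)CC[C@@](C)(O)[C@H]1O)[C@@H]1CC[C@](C)(O)[C@H](Br)C1
F6 | step 10 | (1R,2R,5S,6R)-6-{2-[(1R,3R,4S)-3-bromo-4-hydroxy-4-methylcyclohexyl]prop-2-en-1-yl}-2-hydroxy-2-methyl-5-(prop-1-en-2-yl)cyclohexyl 4-nitrobenzoate | C=C(C[C@@H]1[C@@H](C(=C)C)CC[C@@](C)(O)[C@@H]1OC(=O)c1ccc(cc1)[N+](=O)[O-])[C@@H]1CC[C@](C)(O)[C@H](Br)C1
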